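**Plan** (numbering: C1 = lactone carbonyl … C24 = CH2N of the long chain; C1′–C5′ = the 2-hydroxypentanoyl unit; TBS = tert-butyldimethylsilyl)

1. Retrosynthesis: cut the lactone at the O–C2′ bond (C1 carboxylate oxygen to the propyl-bearing carbon next to the amide carbonyl), then the amide N–C1′, then C17–CH2OH and C17–C18 (two Pd couplings on a C16=C17Br2 unit), C16=C17 and C14=C15 (olefinations from a C13 vinyl group), the C9–C10 ketone bond, C5=C6 and C20–C21.
2. Forward: the C1–C9 acid (from meso-2,4-dimethylglutaric anhydride) and the C10–C15 bromide give the ketone, then the C16 enal, then the C17 gem-dibromide. The C18–C24 vinyl tris-silyl ether (from ethyl (S)-4-chloro-3-hydroxybutanoate) is N-acylated with (R)-2-acetoxypentanoic acid, hydroborated and joined at C17–C18. Hydroxymethylation, saponification, ring closure and desilylation follow.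
3. The only ring, the 28-membered 1-oxa-4-aza macrocycle, is formed in the penultimate step by intramolecular Mitsunobu O-alkylation.
4. Enabling feature: C2′ is a secondary carbinol flanked by the amide carbonyl C1′. It is SN2-activated, does not ionise, and is available in either configuration from norvaline, so the C1 carboxylate oxygen can close the ring at carbon with inversion while the epimerisable C2 acid centre is never acyl-activated.
5. Stereochemistry: C2/C4 from one catalytic desymmetrisation of the meso anhydride; C13 from Cu-catalysed SN2′ ethylation; C23 bought; C20/C21 from one reagent-controlled anti-selective γ-borylallylboration; C2′ from D-norvaline (retentive diazotisation), inverted in the ring closure; 14E from cross-metathesis; 16Z from trans-selective coupling of the gem-dibromide followed by retentive Stille coupling.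

Key step: step 23

Remark (assumption): the senses of induction of (DHQD)2AQN (step 1) and of Taniaphos (step 7) are taken to be those that give the drawn enantiomers; the pseudo-enantiomeric catalyst or the ligand antipode would be used otherwise.

**Route**

Step 1
Reactants: 1 cis-2,4-dimethylglutaric anhydride (meso)
Product: 2 (2R,4S)-5-methoxy-2,4-dimethyl-5-oxopentanoic acid
Conditions: MeOH (10 equiv), (DHQD)2AQN (10 mol%), Et2O, −40 °C
Reagents that add atoms: methanol, CO
Why: Cinchona-alkaloid-catalysed enantioselective alcoholysis (desymmetrisation) of the meso anhydride should open one enantiotopic carbonyl, so both methyl-bearing centres, already cis in the ring, become the syn pair that ends as (2S,4S) in the target in one catalytic event.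

Step 2
Reactants: 2 (2R,4S)-5-methoxy-2,4-dimethyl-5-oxopentanoic acid
Product: 3 methyl (2S,4R)-5-hydroxy-2,4-dimethylpentanoate
Conditions: BH3·SMe2 (1.2 equiv), THF, 0 °C → rt; MeOH quench
Reagents that add atoms: none
Why: Chemoselective borane reduction of a carboxylic acid in the presence of a methyl ester should give the hydroxy ester, which is used at once to forestall δ-lactonisation.

Step 3
Reactants: 3 methyl (2S,4R)-5-hydroxy-2,4-dimethylpentanoate
Product: 4 methyl (2S,4R)-2,4-dimethyl-5-oxopentanoate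
Conditions: Dess–Martin periodinane, NaHCO3, CH2Cl2, 0 °C → rt
Reagents that add atoms: none
Why: Dess–Martin oxidation under buffered, non-basic conditions should give the α-methyl aldehyde without epimerisation.

Step 4
Reactants: 4 methyl (2S,4R)-2,4-dimethyl-5-oxopentanoate; 5 (3-carboxypropyl)triphenylphosphonium bromide
Product: 7 (4Z,6R,8S)-9-methoxy-6,8-dimethyl-9-oxonon-4-enoic acid, via phosphonium ylide 6 (not isolated)
Conditions: 5, NaN(SiMe3)2 (2.0 equiv), THF, 0 °C; then 4, −78 °C → rt; acidic work-up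
Reagents that add atoms: none
Why: Wittig olefination with a non-stabilised, carboxylate-bearing ylide is fast at −78 °C, which should spare the α-stereocentre, and the (Z)-geometry is of no consequence because the alkene is hydrogenated next.

Step 5
Reactants: 7 (4Z,6R,8S)-9-methoxy-6,8-dimethyl-9-oxonon-4-enoic acid
Product: 8 (6S,8S)-9-methoxy-6,8-dimethyl-9-oxononanoic acid
Conditions: H2 (1 atm), 10% Pd/C, EtOAc, rt
Reagents that add atoms: none
Why: Heterogeneous catalytic hydrogenation of the disubstituted alkene should saturate C5–C6 without touching either stereocentre.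

Step 6
Reactants: 9 5-bromopent-1-ene; 10 (E)-1,4-dibromobut-2-ene
Product: 11 (E)-1,6-dibromohex-2-ene
Conditions: second-generation Hoveyda–Grubbs catalyst (2 mol%), 10 (3 equiv), CH2Cl2, 40 °C
Reagents that add atoms: none
Why: Olefin cross-metathesis of a terminal alkene with an excess of a symmetrical internal allylic dibromide should give the (E)-allylic bromide under thermodynamic control.

Step 7
Reactants: 11 (E)-1,6-dibromohex-2-ene
Product: 12 (3R)-6-bromo-3-ethylhex-1-ene
Conditions: EtMgBr (1.2 equiv), CuBr·SMe2 (2 mol%), Taniaphos (2.4 mol%), CH2Cl2, −78 °C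
Reagents that add atoms: ethylmagnesium bromide, CC[Mg]Br
Why: Copper-catalysed asymmetric allylic alkylation (SN2′) with a Grignard reagent should deliver ethyl to the γ-carbon, the chiral ferrocenyl diphosphine–copper complex choosing the alkene face and setting C13 as (R), while the primary alkyl bromide is inert at −78 °C.

Step 8
Reactants: 8 (6S,8S)-9-methoxy-6,8-dimethyl-9-oxononanoic acid; 12 (3R)-6-bromo-3-ethylhex-1-ene
Product: 15 methyl (2S,4S,13R)-13-ethyl-2,4-dimethyl-9-oxopentadec-14-enoate, via acid chloride 13 (not isolated), via alkylzinc bromide 14 (not isolated)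
Conditions: 8, (COCl)2, DMF (cat.), CH2Cl2, 0 °C → rt, evaporate; 12, Zn dust, LiCl, THF, 50 °C; then both, Pd(PPh3)4 (5 mol%), THF, 0 °C → rt
Reagents that add atoms: none
Why: Negishi acylation (zinc insertion into the primary bromide, then palladium-catalysed coupling of the alkylzinc with the acid chloride) should stop at the ketone and tolerate the methyl ester, the terminal alkene and all stereocentres, none of which is α to a reacting carbon.

Step 9
Reactants: 15 methyl (2S,4S,13R)-13-ethyl-2,4-dimethyl-9-oxopentadec-14-enoate; 16 (E)-but-2-enal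
Product: 17 methyl (2S,4S,13R,14E)-13-ethyl-2,4-dimethyl-9,16-dioxohexadec-14-enoate
Conditions: second-generation Hoveyda–Grubbs catalyst (5 mol%), 16 (5 equiv), CH2Cl2, 40 °C
Reagents that add atoms: none
Why: Cross-metathesis of the allylically branched terminal alkene with crotonaldehyde should give the (E)-enal under thermodynamic control and leave the allylic C13 centre untouched.

Step 10
Reactants: 17 methyl (2S,4S,13R,14E)-13-ethyl-2,4-dimethyl-9,16-dioxohexadec-14-enoate
Product: 18 methyl (2S,4S,13R,14E)-17,17-dibromo-13-ethyl-2,4-dimethyl-9-oxoheptadeca-14,16-dienoate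
Conditions: CBr4 (1.5 equiv), PPh3 (3 equiv), CH2Cl2, 0 °C
Reagents that add atoms: carbon tetrabromide, BrC(Br)(Br)Br
Why: Ramirez dibromo-olefination (first stage of the Corey–Fuchs sequence) should convert the aldehyde, far more reactive than the C9 ketone at 0 °C, into the 1,1-dibromo-1,3-diene that carries C17.

Step 11
Reactants: 19 ethyl (3S)-4-chloro-3-hydroxybutanoate
Product: 20 ethyl (3S)-4-azido-3-hydroxybutanoate
Conditions: NaN3 (1.5 equiv), DMF, 80 °C
Reagents that add atoms: sodium azide, [Na+].[N-]=[N+]=[N-]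
Why: SN2 displacement of the primary chloride by azide takes place at the CH2 carbon, so the carbinol centre (future C23) should keep its configuration.

Step 12
Reactants: 20 ethyl (3S)-4-azido-3-hydroxybutanoate
Product: 21 ethyl (3S)-4-azido-3-(TBS-oxy)butanoate
Conditions: TBSCl, imidazole, DMF, rt
Reagents that add atoms: tert-butyldimethylsilyl chloride, CC(C)(C)[Si](C)(C)Cl
Why: Imidazole-promoted silylation of the secondary alcohol should protect C23–OH for the rest of the route.

Step 13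
Reactants: 21 ethyl (3S)-4-azido-3-(TBS-oxy)butanoate
Product: 22 (3S)-4-azido-3-(TBS-oxy)butanal
Conditions: iBu2AlH (1.1 equiv), CH2Cl2, −78 °C; aq. potassium sodium tartrate
Reagents that add atoms: none
Why: Partial ester reduction with iBu2AlH at −78 °C, where the tetrahedral aluminium adduct persists until work-up, should give the aldehyde with the azide untouched.

Step 14
Reactants: 22 (3S)-4-azido-3-(TBS-oxy)butanal; 23 allenylboronic acid pinacol ester
Product: 26 (3R,4S,6S)-7-azido-6-(TBS-oxy)hept-1-ene-3,4-diol, via γ-borylallylborane 24 (not isolated), via borinate adduct 25 (not isolated)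
Conditions: 23, (+)-Ipc2BH [from (−)-α-pinene], THF, 0 °C → rt; then 22, −78 °C; then NaOH, H2O2, 0 °C → rt
Reagents that add atoms: hydrogen peroxide, OO
Why: Hydroboration of the allenylboronate gives the (E)-γ-boryl allylborane, whose allylboration of the aldehyde through a chair (Zimmerman–Traxler) transition state should place the new C21–O and C20–B bonds anti, the isopinocampheyl groups choosing the aldehyde face (reagent control, C21 S), and stereoretentive C–B oxidation then gives the anti-(20R,21S)-diol with the vinyl group in place.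

Step 15
Reactants: 26 (3R,4S,6S)-7-azido-6-(TBS-oxy)hept-1-ene-3,4-diol
Product: 27 (2S,4S,5R)-1-azido-2,4,5-tris(TBS-oxy)hept-6-ene
Conditions: TBSOTf (2.5 equiv), 2,6-lutidine, CH2Cl2, −78 → 0 °C
Reagents that add atoms: tert-butyldimethylsilyl triflate, CC(C)(C)[Si](C)(C)OS(=O)(=O)C(F)(F)F
Why: Silyl triflate silylation should cap both hindered secondary hydroxyls of the vicinal diol.

Step 16
Reactants: 27 (2S,4S,5R)-1-azido-2,4,5-tris(TBS-oxy)hept-6-ene
Product: 28 (2S,4S,5R)-2,4,5-tris(TBS-oxy)hept-6-en-1-amine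
Conditions: PPh3, THF/H2O (10:1), 50 °C
Reagents that add atoms: none
Why: Staudinger reduction should convert the azide into the primary amine without touching the alkene or the silyl ethers.

Step 17
Reactants: 29 D-norvaline
Product: 30 (2R)-2-acetoxypentanoic acid
Conditions: NaNO2, AcOH, rt
Reagents that add atoms: acetic acid, CC(=O)O
Why: Diazotisation of the α-amino acid in acetic acid proceeds with neighbouring carboxylate participation (double inversion), so acetate should replace nitrogen with overall retention.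

Step 18
Reactants: 28 (2S,4S,5R)-2,4,5-tris(TBS-oxy)hept-6-en-1-amine; 30 (2R)-2-acetoxypentanoic acid
Product: 31 (2R)-1-oxo-1-{[(2S,4S,5R)-2,4,5-tris(TBS-oxy)hept-6-en-1-yl]amino}pentan-2-yl acetate
Conditions: EDC·HCl, HOBt, iPr2NEt, CH2Cl2, 0 °C → rt
Reagents that add atoms: none
Why: Carbodiimide/HOBt amide coupling should proceed without loss of the (R) configuration at C2′, because an α-acyloxy acid cannot form an oxazolone.

Step 19
Reactants: 31 (2R)-1-oxo-1-{[(2S,4S,5R)-2,4,5-tris(TBS-oxy)hept-6-en-1-yl]amino}pentan-2-yl acetate; 18 methyl (2S,4S,13R,14E)-17,17-dibromo-13-ethyl-2,4-dimethyl-9-oxoheptadeca-14,16-dienoate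
Product: 33 methyl (2S,4S,13R,14E,16Z,20R,21S,23S)-24-[(2R)-2-acetoxypentanamido]-17-bromo-13-ethyl-2,4-dimethyl-9-oxo-20,21,23-tris(TBS-oxy)tetracosa-14,16-dienoate, via B-alkyl-9-BBN 32 (not isolated)
Conditions: 31, 9-BBN (2 equiv), THF, rt → 40 °C; aq. Cs2CO3; then 18, Pd(dppf)Cl2 (10 mol%), AsPh3, DMF, rt
Reagents that add atoms: none
Why: Anti-Markovnikov hydroboration followed by B-alkyl Suzuki–Miyaura coupling should join C17–C18, because zerovalent palladium adds to a 1,1-dibromoalkene at the less hindered C–Br bond trans to the vinylic substituent, so the alkyl chain enters trans to C15 with retention and the remaining, more hindered cis bromide resists a second coupling at room temperature.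

Step 20
Reactants: 33 methyl (2S,4S,13R,14E,16Z,20R,21S,23S)-24-[(2R)-2-acetoxypentanamido]-17-bromo-13-ethyl-2,4-dimethyl-9-oxo-20,21,23-tris(TBS-oxy)tetracosa-14,16-dienoate
Product: 34 methyl (2S,4S,13R,14E,16Z,20R,21S,23S)-24-[(2R)-2-acetoxypentanamido]-13-ethyl-17-(hydroxymethyl)-2,4-dimethyl-9-oxo-20,21,23-tris(TBS-oxy)tetracosa-14,16-dienoate
Conditions: Bu3SnCH2OH (2 equiv), Pd(PPh3)4 (10 mol%), 1,4-dioxane, 90 °C
Reagents that add atoms: (tributylstannyl)methanol, CCCC[Sn](CCCC)(CCCC)CO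
Why: Stille coupling with selective transfer of the hydroxymethyl group should replace the vinylic bromide with retention, completing the (14E,16Z)-diene with CH2OH cis to C15.

Step 21
Reactants: 34 methyl (2S,4S,13R,14E,16Z,20R,21S,23S)-24-[(2R)-2-acetoxypentanamido]-13-ethyl-17-(hydroxymethyl)-2,4-dimethyl-9-oxo-20,21,23-tris(TBS-oxy)tetracosa-14,16-dienoate
Product: 35 methyl (2S,4S,13R,14E,16Z,20R,21S,23S)-24-[(2R)-2-acetoxypentanamido]-13-ethyl-2,4-dimethyl-9-oxo-20,21,23-tris(TBS-oxy)-17-[(TBS-oxy)methyl]tetracosa-14,16-dienoate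
Conditions: TBSCl, imidazole, CH2Cl2, 0 °C → rt
Reagents that add atoms: tert-butyldimethylsilyl chloride, CC(C)(C)[Si](C)(C)Cl
Why: Silylation of the only free hydroxyl, the primary allylic one, should leave C2′–OH as the single hydroxyl to be freed later.

Step 22
Reactants: 35 methyl (2S,4S,13R,14E,16Z,20R,21S,23S)-24-[(2R)-2-acetoxypentanamido]-13-ethyl-2,4-dimethyl-9-oxo-20,21,23-tris(TBS-oxy)-17-[(TBS-oxy)methyl]tetracosa-14,16-dienoate
Product: 36 (2S,4S,13R,14E,16Z,20R,21S,23S)-13-ethyl-24-[(2R)-2-hydroxypentanamido]-2,4-dimethyl-9-oxo-20,21,23-tris(TBS-oxy)-17-[(TBS-oxy)methyl]tetracosa-14,16-dienoic acid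
Conditions: LiOH (6 equiv), THF/MeOH/H2O, rt; aq. NaHSO4 to pH 4
Reagents that add atoms: lithium hydroxide, [Li+].[OH-]
Why: Saponification should cleave the activated α-acetoxy ester quickly and the hindered methyl ester more slowly, the C2 centre being shielded from enolisation once the carboxylate has formed and the silyl ethers being stable to aqueous hydroxide.

Step 23
Reactants: 36 (2S,4S,13R,14E,16Z,20R,21S,23S)-13-ethyl-24-[(2R)-2-hydroxypentanamido]-2,4-dimethyl-9-oxo-20,21,23-tris(TBS-oxy)-17-[(TBS-oxy)methyl]tetracosa-14,16-dienoic acid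
Product: 38 (2S,6S,8S,9R,12Z,14E,16R,25S,27S)-16-ethyl-25,27-dimethyl-2-propyl-6,8,9-tris(TBS-oxy)-12-[(TBS-oxy)methyl]-1-oxa-4-azacyclooctacosa-12,14-diene-3,20,28-trione, via oxyphosphonium carboxylate 37 (not isolated)
Conditions: PPh3 (6 equiv), DIAD (6 equiv), toluene, 0 °C → rt; 36 added by syringe pump over 8 h (final 1 mM)
Reagents that add atoms: none
Why: PPh3 and DIAD form the phosphonium betaine, which is protonated by the C1 carboxylic acid and passes phosphorus to the only free hydroxyl (C2′–OH), and the C1 carboxylate oxygen then displaces Ph3P=O from C2′ in an intramolecular SN2 reaction. The closest known reaction type is the Mitsunobu macrolactonisation, together with the Mitsunobu inversion of α-hydroxy esters and amides. The ring formed is the 28-membered 1-oxa-4-aza macrocycle, closed by O-alkylation at carbon (28-exo-tet), not by acyl transfer. The new stereocentre C2′ arises by inversion, so the (2′R)-carbinol from D-norvaline becomes (2′S), and the adjacent amide carbonyl accelerates SN2 while disfavouring ionisation. Selectivity among hydroxyls is needed and is secured by the four TBS ethers, the amide N–H being too weakly acidic to act as pronucleophile, and oligomerisation is suppressed by slow addition at high dilution. Because the acid is never turned into an acylating agent, the epimerisable C2 centre next to the carboxyl is not at risk.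

Step 24
Reactants: 38 (2S,6S,8S,9R,12Z,14E,16R,25S,27S)-16-ethyl-25,27-dimethyl-2-propyl-6,8,9-tris(TBS-oxy)-12-[(TBS-oxy)methyl]-1-oxa-4-azacyclooctacosa-12,14-diene-3,20,28-trione
Product: 39 (2S,6S,8S,9R,12Z,14E,16R,25S,27S)-16-ethyl-6,8,9-trihydroxy-12-(hydroxymethyl)-25,27-dimethyl-2-propyl-1-oxa-4-azacyclooctacosa-12,14-diene-3,20,28-trione (target)
Conditions: HF·pyridine, pyridine, THF, 0 °C → rt
Reagents that add atoms: none
Why: Fluoride-mediated global desilylation under buffered, weakly acidic conditions should free the four hydroxyls without acyl migration of the α-acyloxy amide, allylic ionisation or lactone opening.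

**Compound list**

1 | cis-2,4-dimethylglutaric anhydride, meso-(3R,5S)-3,5-dimethyloxane-2,6-dione | C[C@H]1C[C@@H](C)C(=O)OC1=O | starting material
2 | (2R,4S)-5-methoxy-2,4-dimethyl-5-oxopentanoic acid | COC(=O)[C@@H](C)C[C@@H](C)C(=O)O | intermediate
3 | methyl (2S,4R)-5-hydroxy-2,4-dimethylpentanoate | COC(=O)[C@@H](C)C[C@@H](C)CO | intermediate
4 | methyl (2S,4R)-2,4-dimethyl-5-oxopentanoate | COC(=O)[C@@H](C)C[C@@H](C)C=O | intermediate
5 | (3-carboxypropyl)triphenylphosphonium bromide | OC(=O)CCC[P+](c1ccccc1)(c1ccccc1)c1ccccc1.[Br-] | starting material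
6 | sodium 4-(triphenylphosphoranylidene)butanoate | [Na+].[O-]C(=O)CCC=P(c1ccccc1)(c1ccccc1)c1ccccc1 | intermediate (not isolated)
7 | (4Z,6R,8S)-9-methoxy-6,8-dimethyl-9-oxonon-4-enoic acid | COC(=O)[C@@H](C)C[C@@H](C)/C=C\CCC(=O)O | intermediate
8 | (6S,8S)-9-methoxy-6,8-dimethyl-9-oxononanoic acid | COC(=O)[C@@H](C)C[C@@H](C)CCCCC(=O)O | intermediate
9 | 5-bromopent-1-ene | C=CCCCBr | starting material
10 | (E)-1,4-dibromobut-2-ene | BrC/C=C/CBr | starting material
11 | (E)-1,6-dibromohex-2-ene | BrC/C=C/CCCBr | intermediate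
12 | (3R)-6-bromo-3-ethylhex-1-ene | BrCCC[C@@H](CC)C=C | intermediate
13 | methyl (2S,4S)-9-chloro-2,4-dimethyl-9-oxononanoate | COC(=O)[C@@H](C)C[C@@H](C)CCCCC(=O)Cl | intermediate (not isolated)
14 | [(4R)-4-ethylhex-5-en-1-yl]zinc bromide | Br[Zn]CCC[C@@H](CC)C=C | intermediate (not isolated)
15 | methyl (2S,4S,13R)-13-ethyl-2,4-dimethyl-9-oxopentadec-14-enoate | COC(=O)[C@@H](C)C[C@@H](C)CCCCC(=O)CCC[C@@H](CC)C=C | intermediate
16 | (E)-but-2-enal (crotonaldehyde) | C/C=C/C=O | starting material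
17 | methyl (2S,4S,13R,14E)-13-ethyl-2,4-dimethyl-9,16-dioxohexadec-14-enoate | COC(=O)[C@@H](C)C[C@@H](C)CCCCC(=O)CCC[C@@H](CC)/C=C/C=O | intermediate
18 | methyl (2S,4S,13R,14E)-17,17-dibromo-13-ethyl-2,4-dimethyl-9-oxoheptadeca-14,16-dienoate | COC(=O)[C@@H](C)C[C@@H](C)CCCCC(=O)CCC[C@@H](CC)/C=C/C=C(Br)Br | intermediate
19 | ethyl (3S)-4-chloro-3-hydroxybutanoate | CCOC(=O)C[C@H](O)CCl | starting material
20 | ethyl (3S)-4-azido-3-hydroxybutanoate | CCOC(=O)C[C@H](O)CN=[N+]=[N-] | intermediate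
21 | ethyl (3S)-4-azido-3-(TBS-oxy)butanoate | CCOC(=O)C[C@H](O[Si](C)(C)C(C)(C)C)CN=[N+]=[N-] | intermediate
22 | (3S)-4-azido-3-(TBS-oxy)butanal | O=CC[C@H](O[Si](C)(C)C(C)(C)C)CN=[N+]=[N-] | intermediate
23 | allenylboronic acid pinacol ester, 4,4,5,5-tetramethyl-2-(propa-1,2-dien-1-yl)-1,3,2-dioxaborolane | C=C=CB1OC(C)(C)C(C)(C)O1 | starting material
24 | (E)-[3-(pinacolatoboryl)allyl]bis(isopinocampheyl)borane, Ipc groups from (−)-α-pinene | CC1(C)OB(/C=C/CB([C@@H]2[C@@H](C)[C@@H]3C[C@H](C2)C3(C)C)[C@@H]2[C@@H](C)[C@@H]3C[C@H](C2)C3(C)C)OC1(C)C | intermediate (not isolated)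
25 | O-bis(isopinocampheyl)boryl, C-pinacolatoboryl allylboration adduct of 22 (C21–O–BIpc2, C20–Bpin, anti) | C=C[C@@H](B1OC(C)(C)C(C)(C)O1)[C@@H](OB([C@@H]1[C@@H](C)[C@@H]2C[C@H](C1)C2(C)C)[C@@H]1[C@@H](C)[C@@H]2C[C@H](C1)C2(C)C)C[C@H](O[Si](C)(C)C(C)(C)C)CN=[N+]=[N-] | intermediate (not isolated)
26 | (3R,4S,6S)-7-azido-6-(TBS-oxy)hept-1-ene-3,4-diol | C=C[C@@H](O)[C@@H](O)C[C@H](O[Si](C)(C)C(C)(C)C)CN=[N+]=[N-] | intermediate
27 | (2S,4S,5R)-1-azido-2,4,5-tris(TBS-oxy)hept-6-ene | C=C[C@@H](O[Si](C)(C)C(C)(C)C)[C@@H](O[Si](C)(C)C(C)(C)C)C[C@H](O[Si](C)(C)C(C)(C)C)CN=[N+]=[N-] | intermediate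
28 | (2S,4S,5R)-2,4,5-tris(TBS-oxy)hept-6-en-1-amine | C=C[C@@H](O[Si](C)(C)C(C)(C)C)[C@@H](O[Si](C)(C)C(C)(C)C)C[C@H](O[Si](C)(C)C(C)(C)C)CN | intermediate
29 | D-norvaline, (2R)-2-aminopentanoic acid | CCC[C@@H](N)C(=O)O | starting material
30 | (2R)-2-acetoxypentanoic acid | CCC[C@@H](OC(C)=O)C(=O)O | intermediate
31 | (2R)-1-oxo-1-{[(2S,4S,5R)-2,4,5-tris(TBS-oxy)hept-6-en-1-yl]amino}pentan-2-yl acetate | C=C[C@@H](O[Si](C)(C)C(C)(C)C)[C@@H](O[Si](C)(C)C(C)(C)C)C[C@H](O[Si](C)(C)C(C)(C)C)CNC(=O)[C@@H](CCC)OC(C)=O | intermediate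
32 | 9-alkyl-9-borabicyclo[3.3.1]nonane from 31 (boron on C18) | C(C[C@@H](O[Si](C)(C)C(C)(C)C)[C@@H](O[Si](C)(C)C(C)(C)C)C[C@H](O[Si](C)(C)C(C)(C)C)CNC(=O)[C@@H](CCC)OC(C)=O)B1C2CCCC1CCC2 | intermediate (not isolated)
33 | methyl (2S,4S,13R,14E,16Z,20R,21S,23S)-24-[(2R)-2-acetoxypentanamido]-17-bromo-13-ethyl-2,4-dimethyl-9-oxo-20,21,23-tris(TBS-oxy)tetracosa-14,16-dienoate | COC(=O)[C@@H](C)C[C@@H](C)CCCCC(=O)CCC[C@@H](CC)/C=C/C=C(\Br)CC[C@@H](O[Si](C)(C)C(C)(C)C)[C@@H](O[Si](C)(C)C(C)(C)C)C[C@H](O[Si](C)(C)C(C)(C)C)CNC(=O)[C@@H](CCC)OC(C)=O | intermediate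
34 | methyl (2S,4S,13R,14E,16Z,20R,21S,23S)-24-[(2R)-2-acetoxypentanamido]-13-ethyl-17-(hydroxymethyl)-2,4-dimethyl-9-oxo-20,21,23-tris(TBS-oxy)tetracosa-14,16-dienoate | COC(=O)[C@@H](C)C[C@@H](C)CCCCC(=O)CCC[C@@H](CC)/C=C/C=C(\CO)CC[C@@H](O[Si](C)(C)C(C)(C)C)[C@@H](O[Si](C)(C)C(C)(C)C)C[C@H](O[Si](C)(C)C(C)(C)C)CNC(=O)[C@@H](CCC)OC(C)=O | intermediate
35 | methyl (2S,4S,13R,14E,16Z,20R,21S,23S)-24-[(2R)-2-acetoxypentanamido]-13-ethyl-2,4-dimethyl-9-oxo-20,21,23-tris(TBS-oxy)-17-[(TBS-oxy)methyl]tetracosa-14,16-dienoate | COC(=O)[C@@H](C)C[C@@H](C)CCCCC(=O)CCC[C@@H](CC)/C=C/C=C(\CO[Si](C)(C)C(C)(C)C)CC[C@@H](O[Si](C)(C)C(C)(C)C)[C@@H](O[Si](C)(C)C(C)(C)C)C[C@H](O[Si](C)(C)C(C)(C)C)CNC(=O)[C@@H](CCC)OC(C)=O | intermediate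
36 | (2S,4S,13R,14E,16Z,20R,21S,23S)-13-ethyl-24-[(2R)-2-hydroxypentanamido]-2,4-dimethyl-9-oxo-20,21,23-tris(TBS-oxy)-17-[(TBS-oxy)methyl]tetracosa-14,16-dienoic acid | OC(=O)[C@@H](C)C[C@@H](C)CCCCC(=O)CCC[C@@H](CC)/C=C/C=C(\CO[Si](C)(C)C(C)(C)C)CC[C@@H](O[Si](C)(C)C(C)(C)C)[C@@H](O[Si](C)(C)C(C)(C)C)C[C@H](O[Si](C)(C)C(C)(C)C)CNC(=O)[C@@H](CCC)O | intermediate
37 | C2′-O-triphenylphosphonium C1-carboxylate zwitterion of 36 | [O-]C(=O)[C@@H](C)C[C@@H](C)CCCCC(=O)CCC[C@@H](CC)/C=C/C=C(\CO[Si](C)(C)C(C)(C)C)CC[C@@H](O[Si](C)(C)C(C)(C)C)[C@@H](O[Si](C)(C)C(C)(C)C)C[C@H](O[Si](C)(C)C(C)(C)C)CNC(=O)[C@@H](CCC)O[P+](c1ccccc1)(c1ccccc1)c1ccccc1 | intermediate (not isolated)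
38 | (2S,6S,8S,9R,12Z,14E,16R,25S,27S)-16-ethyl-25,27-dimethyl-2-propyl-6,8,9-tris(TBS-oxy)-12-[(TBS-oxy)methyl]-1-oxa-4-azacyclooctacosa-12,14-diene-3,20,28-trione | CCC[C@@H]1OC(=O)[C@@H](C)C[C@@H](C)CCCCC(=O)CCC[C@@H](CC)/C=C/C=C(\CO[Si](C)(C)C(C)(C)C)CC[C@@H](O[Si](C)(C)C(C)(C)C)[C@@H](O[Si](C)(C)C(C)(C)C)C[C@H](O[Si](C)(C)C(C)(C)C)CNC1=O | intermediate
39 | (2S,6S,8S,9R,12Z,14E,16R,25S,27S)-16-ethyl-6,8,9-trihydroxy-12-(hydroxymethyl)-25,27-dimethyl-2-propyl-1-oxa-4-azacyclooctacosa-12,14-diene-3,20,28-trione | CCC[C@@H]1OC(=O)[C@@H](C)C[C@@H](C)CCCCC(=O)CCC[C@@H](CC)/C=C/C=C(\CO)CC[C@@H](O)[C@@H](O)C[C@H](O)CNC1=O | target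

**Totals**

Total step count: 24. Longest linear sequence: 14 steps (1–5, 8–10, 19–24).

**Steps most likely to fail**

Step 19. The hydroboration of the vinyl group next to a silyloxy-bearing carbon may be incomplete, and under the aqueous-base coupling the trans-selectivity may erode or a second alkylation may occur at the remaining C–Br bond. The fallback sets out from 31 and uses an organozinc under anhydrous Negishi conditions. Hydroboration with 9-BBN and oxidation with NaBO3·4H2O should give the primary alcohol (2R)-1-{[(2S,4S,5R)-7-hydroxy-2,4,5-tris(TBS-oxy)heptyl]amino}-1-oxopentan-2-yl acetate F1. I2, PPh3 and imidazole should convert it into the primary iodide (2R)-1-{[(2S,4S,5R)-7-iodo-2,4,5-tris(TBS-oxy)heptyl]amino}-1-oxopentan-2-yl acetate F2. Zinc insertion (Zn dust, LiCl, THF) should give the alkylzinc iodide F3, which is coupled with 18 using PdCl2(DPEphos) in THF/DMF at rt, a wide-bite-angle catalyst known for trans-selective monoalkylation of 1,1-dibromoalkenes. This comes back to the route at 33.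

Step 20. Oxidative addition at the hindered vinylic bromide cis to the diene may be slow, leaving time for protodestannylation of the reagent or butyl transfer. The fallback sets out from 33 and introduces the carbon as CO. Palladium-catalysed reductive carbonylation (CO, Bu3SnH added slowly, Pd(PPh3)4, toluene, 50 °C) should give the dienal methyl (2S,4S,13R,14E,16Z,20R,21S,23S)-24-[(2R)-2-acetoxypentanamido]-13-ethyl-17-formyl-2,4-dimethyl-9-oxo-20,21,23-tris(TBS-oxy)tetracosa-14,16-dienoate F4. Aldehyde-selective reduction (NaBH4, CH2Cl2/EtOH, −78 °C, where the C9 ketone reacts far more slowly) comes back to the route at 34.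

Step 23. Intermolecular esterification may outrun the entropically costly 28-membered closure, and the long-lived oxyphosphonium ion may eliminate to the α,β-unsaturated amide. The fallback sets out from 35, inverts C2′ intermolecularly and closes the ring by acyl activation instead. K2CO3 in MeOH at 0 °C should remove only the acetate to give the (2′R)-hydroxy amide methyl ester F5. Intermolecular Mitsunobu esterification with 4-nitrobenzoic acid (PPh3, DIAD, THF) should give the inverted (2′S)-4-nitrobenzoate F6. LiOH in THF/MeOH/H2O should cleave both esters to the (2′S)-hydroxy seco acid F7. Shiina macrolactonisation (2-methyl-6-nitrobenzoic anhydride, DMAP, toluene, high dilution) then closes the ring at the C1 acyl–oxygen bond with retention at C2′ and comes back to the route at 38.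

**Further compounds**

F1 | step 19 | (2R)-1-{[(2S,4S,5R)-7-hydroxy-2,4,5-tris(TBS-oxy)heptyl]amino}-1-oxopentan-2-yl acetate | OCC[C@@H](O[Si](C)(C)C(C)(C)C)[C@@H](O[Si](C)(C)C(C)(C)C)C[C@H](O[Si](C)(C)C(C)(C)C)CNC(=O)[C@@H](CCC)OC(C)=O
F2 | step 19 | (2R)-1-{[(2S,4S,5R)-7-iodo-2,4,5-tris(TBS-oxy)heptyl]amino}-1-oxopentan-2-yl acetate | ICC[C@@H](O[Si](C)(C)C(C)(C)C)[C@@H](O[Si](C)(C)C(C)(C)C)C[C@H](O[Si](C)(C)C(C)(C)C)CNC(=O)[C@@H](CCC)OC(C)=O
F3 | step 19 | alkylzinc iodide from F2 (zinc on C18) | I[Zn]CC[C@@H](O[Si](C)(C)C(C)(C)C)[C@@H](O[Si](C)(C)C(C)(C)C)C[C@H](O[Si](C)(C)C(C)(C)C)CNC(=O)[C@@H](CCC)OC(C)=O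
F4 | step 20 | methyl (2S,4S,13R,14E,16Z,20R,21S,23S)-24-[(2R)-2-acetoxypentanamido]-13-ethyl-17-formyl-2,4-dimethyl-9-oxo-20,21,23-tris(TBS-oxy)tetracosa-14,16-dienoate | COC(=O)[C@@H](C)C[C@@H](C)CCCCC(=O)CCC[C@@H](CC)/C=C/C=C(\C=O)CC[C@@H](O[Si](C)(C)C(C)(C)C)[C@@H](O[Si](C)(C)C(C)(C)C)C[C@H](O[Si](C)(C)C(C)(C)C)CNC(=O)[C@@H](CCC)OC(C)=O
F5 | step 23 | methyl (2S,4S,13R,14E,16Z,20R,21S,23S)-13-ethyl-24-[(2R)-2-hydroxypentanamido]-2,4-dimethyl-9-oxo-20,21,23-tris(TBS-oxy)-17-[(TBS-oxy)methyl]tetracosa-14,16-dienoate | COC(=O)[C@@H](C)C[C@@H](C)CCCCC(=O)CCC[C@@H](CC)/C=C/C=C(\CO[Si](C)(C)C(C)(C)C)CC[C@@H](O[Si](C)(C)C(C)(C)C)[C@@H](O[Si](C)(C)C(C)(C)C)C[C@H](O[Si](C)(C)C(C)(C)C)CNC(=O)[C@@H](CCC)O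
F6 | step 23 | methyl (2S,4S,13R,14E,16Z,20R,21S,23S)-13-ethyl-2,4-dimethyl-24-{(2S)-2-[(4-nitrobenzoyl)oxy]pentanamido}-9-oxo-20,21,23-tris(TBS-oxy)-17-[(TBS-oxy)methyl]tetracosa-14,16-dienoate | COC(=O)[C@@H](C)C[C@@H](C)CCCCC(=O)CCC[C@@H](CC)/C=C/C=C(\CO[Si](C)(C)C(C)(C)C)CC[C@@H](O[Si](C)(C)C(C)(C)C)[C@@H](O[Si](C)(C)C(C)(C)C)C[C@H](O[Si](C)(C)C(C)(C)C)CNC(=O)[C@H](CCC)OC(=O)c1ccc(cc1)[N+](=O)[O-]
F7 | step 23 | (2S,4S,13R,14E,16Z,20R,21S,23S)-13-ethyl-24-[(2S)-2-hydroxypentanamido]-2,4-dimethyl-9-oxo-20,21,23-tris(TBS-oxy)-17-[(TBS-oxy)methyl]tetracosa-14,16-dienoic acid | OC(=O)[C@@H](C)C[C@@H](C)CCCCC(=O)CCC[C@@H](CC)/C=C/C=C(\CO[Si](C)(C)C(C)(C)C)CC[C@@H](O[Si](C)(C)C(C)(C)C)[C@@H](O[Si](C)(C)C(C)(C)C)C[C@H](O[Si](C)(C)C(C)(C)C)CNC(=O)[C@H](CCC)O
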